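**Retrosynthetic overview**

- The strategy rests on upper C4: a diarylmethine carbon bonded to C4a of the upper ring A and to C8 of the lower ring A, and ortho to the ring oxygen O1 on C8a. O1–C8a–C4a–C4 is therefore an o-quinone methide heterodiene and C2–C3 its two-carbon partner.
- The upper pyran ring is the only ring made, and it is made last: [4+2] of the methide from an o-hydroxybenzhydrol with a (Z)-2-arylvinyl acetate under a chiral phosphoric acid (bonds O1–C2 and C3–C4), then saponification and hydrogenolysis.
- The benzhydrol comes from the C8 aryl Grignard reagent of the lower unit (8-iodide, I/Mg exchange) and 2-(allyloxy)-4,6-bis(benzyloxy)benzaldehyde. The allyl group is removed with palladium under neutral conditions, because acid would ionise the carbinol.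
- The lower unit is (−)-epicatechin, which brings both lower rings and C2/C3. C4 is set by DDQ oxidation and Mukaiyama-type alkylation with a silyl ketene acetal.
- The (Z)-enol acetate is made geometrically pure from the aryl alkyne by ruthenium-catalysed anti-Markovnikov addition of acetic acid.

Key step: step 12

Assumption: the sense of induction of the binaphthyl phosphoric acid cannot be derived for this methide, so whichever antipode proves to furnish 17 is the one used.
Remark: 11 and 12 are mixtures of carbinol epimers and the exocyclic double bond geometry of 16 is left open; both elements vanish or equilibrate in step 12.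

**Step 1**
Reactants: 1 (−)-epicatechin
Product: 2 5,7,3',4'-tetra-O-benzyl-(−)-epicatechin
Conditions: BnBr (4.2 equiv), K2CO3, DMF, 0 °C → rt
Reagents that add atoms: benzyl bromide, BrCc1ccccc1
Why: Williamson etherification with a carbonate base alkylates the four phenols and leaves the secondary 3-OH free, and C2 and C3 are not touched under these conditions.

**Step 2**
Reactants: 2 5,7,3',4'-tetra-O-benzyl-(−)-epicatechin
Product: 3 4β-(2-ethoxyethoxy)-5,7,3',4'-tetra-O-benzylepicatechin
Conditions: DDQ (2 equiv), 2-ethoxyethanol (5 equiv), CH2Cl2, rt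
Reagents that add atoms: 2-ethoxyethanol, CCOCCO
Why: DDQ benzylic oxidation removes hydride from C4, which the 5,7-dialkoxy ring A activates, and the alcohol should capture the cation on the β face, anti to the 3-OH and the C2 aryl group, which sets the 3,4-trans ether.

**Step 3**
Reactants: 3 4β-(2-ethoxyethoxy)-5,7,3',4'-tetra-O-benzylepicatechin
Product: 4 4β-(2-ethoxyethoxy)-3,5,7,3',4'-penta-O-benzylepicatechin
Conditions: NaH, BnBr, Bu4NI (cat.), DMF, 0 °C → rt
Reagents that add atoms: benzyl bromide, BrCc1ccccc1
Why: Williamson etherification of the secondary alkoxide, in which the C4 benzylic ether is stable to base and no stereocentre is affected.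

**Step 4**
Reactants: 4 4β-(2-ethoxyethoxy)-3,5,7,3',4'-penta-O-benzylepicatechin
Product: 5 methyl 2-[(2R,3R,4S)-3,5,7-tris(benzyloxy)-2-[3,4-bis(benzyloxy)phenyl]chroman-4-yl]acetate
Conditions: CH2=C(OMe)OTBS (3 equiv), TMSOTf (0.2 equiv), CH2Cl2, −78 °C
Reagents that add atoms: 1-(tert-butyldimethylsilyloxy)-1-methoxyethene, C=C(OC)O[Si](C)(C)C(C)(C)C
Why: Mukaiyama-type SN1 alkylation, in which TMSOTf ionises the C4 ether to the benzylic cation stabilised by ring A and the silyl ketene acetal should attack the β face, anti to the 3-benzyloxy group and the C2 aryl group, which sets C4 as S (3,4-trans).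

**Step 5**
Reactants: 5 methyl 2-[(2R,3R,4S)-3,5,7-tris(benzyloxy)-2-[3,4-bis(benzyloxy)phenyl]chroman-4-yl]acetate
Product: 6 8-iodo derivative of 5
Conditions: NIS (1.0 equiv), DMF, 0 °C, dark
Reagents that add atoms: N-iodosuccinimide, O=C1CCC(=O)N1I
Why: Electrophilic aromatic iodination of the phloroglucinol-type ring A should go to C8, which is flanked by one benzyloxy group and the ring oxygen, and not to C6 between two benzyloxy groups, as is known for the bromination of benzylated flavan-3-ols.

**Step 6**
Reactants: 7 2,4,6-trihydroxybenzaldehyde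
Product: 8 4,6-bis(benzyloxy)-2-hydroxybenzaldehyde
Conditions: BnBr (2.1 equiv), K2CO3, DMF, rt
Reagents that add atoms: benzyl bromide, BrCc1ccccc1
Why: Williamson etherification stops at the dibenzyl ether because the last hydroxyl is hydrogen-bonded to the formyl group and is the least reactive.

**Step 7**
Reactants: 8 4,6-bis(benzyloxy)-2-hydroxybenzaldehyde
Product: 9 2-(allyloxy)-4,6-bis(benzyloxy)benzaldehyde
Conditions: allyl bromide, K2CO3, DMF, 50 °C
Reagents that add atoms: allyl bromide, C=CCBr
Why: Williamson etherification of the chelated phenol under mild heating gives an allyl ether that withstands the Grignard step and can be removed later without acid.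

**Step 8**
Reactants: 6 8-iodo derivative of 5; 9 2-(allyloxy)-4,6-bis(benzyloxy)benzaldehyde
Product: 11 lower-unit methyl ester bearing at C8 a [2-(allyloxy)-4,6-bis(benzyloxy)phenyl](hydroxy)methyl group (both carbinol epimers), via C8 arylmagnesium chloride 10 (not isolated)
Conditions: iPrMgCl·LiCl (1.05 equiv), THF, −30 °C; then 9 (1.2 equiv), −30 → 0 °C; aq. NH4Cl
Reagents that add atoms: none
Why: Iodine–magnesium exchange (Knochel type) should be fast for an aryl iodide with two ortho oxygen substituents and spare the methyl ester at this temperature, and the aryl Grignard reagent adds to the aldehyde much faster than to the ester, the new carbinol centre being formed without control because it is erased in step 12.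

**Step 9**
Reactants: 11 O-allyl benzhydrol
Product: 12 lower-unit methyl ester bearing at C8 a [2-hydroxy-4,6-bis(benzyloxy)phenyl](hydroxy)methyl group (both carbinol epimers)
Conditions: Pd(PPh3)4 (5 mol%), morpholine (5 equiv), THF, rt; filtration through neutral alumina, used at once
Reagents that add atoms: none
Why: Tsuji–Trost deallylation, in which zerovalent palladium turns the aryl allyl ether into a π-allyl complex that morpholine traps, frees the phenol under neutral conditions that do not ionise the acid-labile benzhydrol or touch the benzyl ethers and the ester.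

**Step 10**
Reactants: 13 3,4-bis(benzyloxy)benzaldehyde
Product: 14 1,2-bis(benzyloxy)-4-ethynylbenzene
Conditions: dimethyl (1-diazo-2-oxopropyl)phosphonate, K2CO3, MeOH/THF, rt
Reagents that add atoms: dimethyl (1-diazo-2-oxopropyl)phosphonate, CC(=O)C(=[N+]=[N-])P(=O)(OC)OC
Why: Ohira–Bestmann (Seyferth–Gilbert) homologation converts the aryl aldehyde into the terminal alkyne through a diazoalkene and an alkylidene carbene that undergoes a 1,2-hydrogen shift.

**Step 11**
Reactants: 14 1,2-bis(benzyloxy)-4-ethynylbenzene
Product: 15 (Z)-2-[3,4-bis(benzyloxy)phenyl]vinyl acetate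
Conditions: AcOH (1.5 equiv), [RuCl2(p-cymene)]2 (1 mol%), P(4-ClC6H4)3 (3 mol%), DMAP (4 mol%), toluene, 60 °C
Reagents that add atoms: acetic acid, CC(=O)O
Why: Ruthenium-catalysed anti-Markovnikov hydro-acyloxylation of a terminal alkyne runs through a ruthenium vinylidene whose α-carbon takes up the carboxylate, and protonolysis should deliver the (Z)-enol ester.

**Step 12**
Reactants: 12 o-hydroxybenzhydrol; 15 (Z)-2-[3,4-bis(benzyloxy)phenyl]vinyl acetate
Product: 17 nona-O-benzyl upper-3-O-acetyl methyl ester of the target (upper pyran 2R,3R,4R), via o-quinone methide 16 (not isolated)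
Conditions: 3,3'-bis(2,4,6-triisopropylphenyl)-1,1'-binaphthyl-2,2'-diyl hydrogen phosphate (10 mol%, enantiomer giving the 2R,3R,4R upper pyran), 15 (3 equiv), 5 Å molecular sieves, toluene, −30 °C, slow addition of 12
Reagents that add atoms: none
Why: Proposed new method: the phosphoric acid protonates the carbinol of 12, water leaves, and the o-quinone methide 16 (heterodiene O1=C8a–C4a=C4 of the upper ring A) stays hydrogen-bonded to the phosphate while the alkene of 15 adds in an asynchronous inverse-demand hetero-Diels–Alder reaction in which C3 bonds to C4 ahead of the bond from the dialkoxybenzylic C2 to O1. The closest known reaction type is the chiral-phosphoric-acid-catalysed [4+2] cycloaddition of o-quinone methides from o-hydroxybenzhydrols with styrenes and β-alkylstyrenes, which has not been shown with a 2-arylvinyl ester as the two-carbon partner or with the exo outcome needed here. The upper pyran ring closes by intermolecular [4+2] cycloaddition with both bonds formed on one face of each partner, and if bond formation becomes stepwise the second bond is a 6-endo capture of the benzylic cation by O1. C2 and C3 should come out cis because the (Z)-geometry of 15 is carried over suprafacially; C4 should come out trans to C3 because the alkene places H-3, not the acetoxy group, next to the twisted 2,6-dioxygenated lower aryl group on the methide carbon (exo orientation of both alkene substituents, which also gives the 2,4-trans diaryl relation); the absolute sense comes from the catalyst pocket, which covers one face of the methide. The regiochemistry (aryl at C2, acetoxy at C3) rests on the 3,4-bis(benzyloxy)phenyl group stabilising positive charge far better than the acetoxy group, so that the acetoxy-bearing carbon is the nucleophilic one. Toluene at low temperature, molecular sieves and slow addition of 12 to an excess of 15 are meant to keep the ion pair tight (no rotation about C2–C3, no acetoxy participation), to stop hydrolysis of 15 by the water set free and to suppress self-condensation of 16.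

**Step 13**
Reactants: 17 protected dimer
Product: 18 nona-O-benzyl dimer with free upper 3-OH and free carboxylic acid
Conditions: LiOH (10 equiv), THF/MeOH/H2O, rt → 40 °C; then 1 M HCl to pH 4, 0 °C
Reagents that add atoms: lithium hydroxide, [Li+].[OH-]
Why: Saponification cleaves the methyl ester and the secondary acetate by acyl–oxygen fission, so no stereocentre is involved, and the benzyl ethers and the interflavan bond are stable to base.

**Step 14**
Reactants: 18 nona-O-benzyl dimer acid
Product: 19 target, epicatechin-(4β→8)-4β-carboxymethylepicatechin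
Conditions: H2 (1 atm), Pd(OH)2/C, THF/MeOH/H2O, rt; filtration, lyophilisation
Reagents that add atoms: none
Why: Catalytic hydrogenolysis over Pearlman's catalyst removes the nine benzyl ethers under neutral conditions, as is usual for benzylated procyanidins, and leaves the ring C–O bonds and all six stereocentres intact.

**Compound list**

1 | (−)-epicatechin, (2R,3R)-2-(3,4-dihydroxyphenyl)chromane-3,5,7-triol | C1c2c(O)cc(O)cc2O[C@H](c2ccc(O)c(O)c2)[C@@H]1O | starting material
2 | 5,7,3',4'-tetra-O-benzyl-(−)-epicatechin (2R,3R; 3-OH free) | C1c2c(OCc3ccccc3)cc(OCc3ccccc3)cc2O[C@H](c2ccc(OCc3ccccc3)c(OCc3ccccc3)c2)[C@@H]1O | intermediate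
3 | 4β-(2-ethoxyethoxy)-5,7,3',4'-tetra-O-benzylepicatechin (2,3-cis, 3,4-trans, 3-OH free) | CCOCCO[C@H]1c2c(OCc3ccccc3)cc(OCc3ccccc3)cc2O[C@H](c2ccc(OCc3ccccc3)c(OCc3ccccc3)c2)[C@@H]1O | intermediate
4 | 4β-(2-ethoxyethoxy)-3,5,7,3',4'-penta-O-benzylepicatechin | CCOCCO[C@H]1c2c(OCc3ccccc3)cc(OCc3ccccc3)cc2O[C@H](c2ccc(OCc3ccccc3)c(OCc3ccccc3)c2)[C@@H]1OCc1ccccc1 | intermediate
5 | methyl 2-[(2R,3R,4S)-3,5,7-tris(benzyloxy)-2-[3,4-bis(benzyloxy)phenyl]chroman-4-yl]acetate (lower unit, C4 side chain β) | COC(=O)C[C@H]1c2c(OCc3ccccc3)cc(OCc3ccccc3)cc2O[C@H](c2ccc(OCc3ccccc3)c(OCc3ccccc3)c2)[C@@H]1OCc1ccccc1 | intermediate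
6 | 8-iodo derivative of 5 | COC(=O)C[C@H]1c2c(OCc3ccccc3)cc(OCc3ccccc3)c(I)c2O[C@H](c2ccc(OCc3ccccc3)c(OCc3ccccc3)c2)[C@@H]1OCc1ccccc1 | intermediate
7 | 2,4,6-trihydroxybenzaldehyde | O=Cc1c(O)cc(O)cc1O | starting material
8 | 4,6-bis(benzyloxy)-2-hydroxybenzaldehyde | O=Cc1c(O)cc(OCc2ccccc2)cc1OCc1ccccc1 | intermediate
9 | 2-(allyloxy)-4,6-bis(benzyloxy)benzaldehyde | O=Cc1c(OCC=C)cc(OCc2ccccc2)cc1OCc1ccccc1 | intermediate
10 | C8 arylmagnesium chloride of the lower unit (from 6, as its LiCl complex) | COC(=O)C[C@H]1c2c(OCc3ccccc3)cc(OCc3ccccc3)c([Mg]Cl)c2O[C@H](c2ccc(OCc3ccccc3)c(OCc3ccccc3)c2)[C@@H]1OCc1ccccc1 | intermediate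
11 | lower-unit methyl ester with a [2-(allyloxy)-4,6-bis(benzyloxy)phenyl](hydroxy)methyl group at C8, both carbinol epimers | COC(=O)C[C@H]1c2c(OCc3ccccc3)cc(OCc3ccccc3)c(C(O)c3c(OCC=C)cc(OCc4ccccc4)cc3OCc3ccccc3)c2O[C@H](c2ccc(OCc3ccccc3)c(OCc3ccccc3)c2)[C@@H]1OCc1ccccc1 | intermediate
12 | lower-unit methyl ester with a [2-hydroxy-4,6-bis(benzyloxy)phenyl](hydroxy)methyl group at C8, both carbinol epimers | COC(=O)C[C@H]1c2c(OCc3ccccc3)cc(OCc3ccccc3)c(C(O)c3c(O)cc(OCc4ccccc4)cc3OCc3ccccc3)c2O[C@H](c2ccc(OCc3ccccc3)c(OCc3ccccc3)c2)[C@@H]1OCc1ccccc1 | intermediate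
13 | 3,4-bis(benzyloxy)benzaldehyde | O=Cc1ccc(OCc2ccccc2)c(OCc2ccccc2)c1 | starting material
14 | 1,2-bis(benzyloxy)-4-ethynylbenzene | C#Cc1ccc(OCc2ccccc2)c(OCc2ccccc2)c1 | intermediate
15 | (Z)-2-[3,4-bis(benzyloxy)phenyl]vinyl acetate | CC(=O)O/C=C\c1ccc(OCc2ccccc2)c(OCc2ccccc2)c1 | intermediate
16 | o-quinone methide: 3,5-bis(benzyloxy)-6-(arylmethylidene)cyclohexa-2,4-dienone, aryl = C8 of the lower unit, double bond geometry open | COC(=O)C[C@H]1c2c(OCc3ccccc3)cc(OCc3ccccc3)c(C=C3C(=O)C=C(OCc4ccccc4)C=C3OCc3ccccc3)c2O[C@H](c2ccc(OCc3ccccc3)c(OCc3ccccc3)c2)[C@@H]1OCc1ccccc1 | intermediate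
17 | protected target: nona-O-benzyl, upper 3-O-acetyl, methyl ester; upper unit 2R,3R,4R (2,3-cis, 3,4-trans), lower unit 2R,3R,4S | COC(=O)C[C@H]1c2c(OCc3ccccc3)cc(OCc3ccccc3)c([C@H]3c4c(OCc5ccccc5)cc(OCc5ccccc5)cc4O[C@H](c4ccc(OCc5ccccc5)c(OCc5ccccc5)c4)[C@@H]3OC(C)=O)c2O[C@H](c2ccc(OCc3ccccc3)c(OCc3ccccc3)c2)[C@@H]1OCc1ccccc1 | intermediate
18 | nona-O-benzyl dimer with free upper 3-OH and free carboxylic acid | OC(=O)C[C@H]1c2c(OCc3ccccc3)cc(OCc3ccccc3)c([C@H]3c4c(OCc5ccccc5)cc(OCc5ccccc5)cc4O[C@H](c4ccc(OCc5ccccc5)c(OCc5ccccc5)c4)[C@@H]3O)c2O[C@H](c2ccc(OCc3ccccc3)c(OCc3ccccc3)c2)[C@@H]1OCc1ccccc1 | intermediate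
19 | CNP0190976.1, epicatechin-(4β→8)-4β-carboxymethylepicatechin | O=C(O)C[C@H]1c2c(O)cc(O)c([C@H]3c4c(O)cc(O)cc4O[C@H](c4ccc(O)c(O)c4)[C@@H]3O)c2O[C@H](c2ccc(O)c(O)c2)[C@@H]1O | target

**Step count**

Total: 14 steps. Longest linear sequence: 10 steps (1, 2, 3, 4, 5, 8, 9, 12, 13, 14).

**Steps most likely to fail**

Step 12. The methide–alkene union may become stepwise, so that rotation about C2–C3 or acetoxy participation in the benzylic cation erodes the 2,3-cis relation. The alkene may also approach endo and give the 3,4-cis isomer, the catalyst may fail to override the facial bias of the lower unit, and the methide may self-condense on the electron-rich rings or be reduced by hydride transfer from an ortho benzyloxy group. The fallback is the known Lewis-acid coupling of flavan units. It sets out from 3, which Ac2O/pyridine/DMAP converts into 3-O-acetyl-4β-(2-ethoxyethoxy)-5,7,3',4'-tetra-O-benzylepicatechin F1. With TMSOTf (cat.) in CH2Cl2 at −78 °C, F1 ionises at C4 and is attacked at C8 by an excess of the lower unit 5, anti to the 3-acetoxy group. This forms the 4β→8 bond and comes back to the route at 17, leaving out steps 5 to 12.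

Step 8. The iodine–magnesium exchange may be incomplete, the Grignard reagent may be consumed by the ester of a second molecule, or the addition may stall because both partners carry two ortho substituents. The fallback reverses the polarity and sets out from 5. Vilsmeier–Haack formylation (POCl3, DMF, 0 °C → rt, aqueous NaOAc) should give the 8-formyl lower-unit ester F2. Purchased 3,5-bis(benzyloxy)phenol (Oc1cc(OCc2ccccc2)cc(OCc2ccccc2)c1) is converted with EtMgBr into bromomagnesium 3,5-bis(benzyloxy)phenoxide F3. F3 adds to F2 in toluene through its ortho carbon in a chelated six-membered transition state (ortho-hydroxyalkylation of a magnesium phenoxide), which comes back to the route at 12 and leaves out 6, 9 and 11.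

Step 14. The hydrogenolysis of nine benzyl ethers may stop early, prolonged exposure may open the benzylic C2–O1 bonds, and the free carboxylic acid may lactonise onto the lower 5-OH or promote cleavage of the interflavan bond. The fallback changes the order of deprotection and sets out from 17. Hydrogenolysis (H2, Pd(OH)2/C, THF/MeOH) of the neutral ester first gives the nonaphenol methyl ester 3-O-acetate F4. Its two esters are then cleaved with degassed aqueous LiOH in THF under argon at 0 °C in the presence of sodium ascorbate, followed by acidification to pH 4, which comes back to the route at 19.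

**Further compounds**

F1 | step 12 | 3-O-acetyl-4β-(2-ethoxyethoxy)-5,7,3',4'-tetra-O-benzylepicatechin | CCOCCO[C@H]1c2c(OCc3ccccc3)cc(OCc3ccccc3)cc2O[C@H](c2ccc(OCc3ccccc3)c(OCc3ccccc3)c2)[C@@H]1OC(C)=O
F2 | step 8 | 8-formyl derivative of 5 | COC(=O)C[C@H]1c2c(OCc3ccccc3)cc(OCc3ccccc3)c(C=O)c2O[C@H](c2ccc(OCc3ccccc3)c(OCc3ccccc3)c2)[C@@H]1OCc1ccccc1
F3 | step 8 | bromomagnesium 3,5-bis(benzyloxy)phenoxide | Br[Mg]Oc1cc(OCc2ccccc2)cc(OCc2ccccc2)c1
F4 | step 14 | methyl ester upper-3-O-acetate of the target with all nine hydroxyl groups free | COC(=O)C[C@H]1c2c(O)cc(O)c([C@H]3c4c(O)cc(O)cc4O[C@H](c4ccc(O)c(O)c4)[C@@H]3OC(C)=O)c2O[C@H](c2ccc(O)c(O)c2)[C@@H]1O
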